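The route rests on cutting the C2–C1' bond between the tetradecyl chain and the pyridine ring of the quinolone. The precursor is 4-methoxyquinoline 1. Its pyridine ring has two electron-poor carbons, C2 and C4. C4 already carries the future carbonyl oxygen as OMe, so the C2–H next to N1 is the only site open to a nucleophilic radical. One decarboxylative Minisci reaction with pentadecanoic acid 2 installs the whole unfunctionalised C14 chain and gives 3, a constitutional isomer of the target. Moving the methyl group from O4 to N1 (N-methylation to salt 4, then iodide dealkylation) delivers 5.

Key step: step 1

Remark on the chemistry: N-protonated forms present in acidic media are counted as the same numbered compound as the free base; the C15 acid loses CO2 to give the C14 chain; the target has no stereocentre, so no stereocontrol is needed.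

Step 1
Reactants: 1 4-methoxyquinoline; 2 pentadecanoic acid
Product: 3 4-methoxy-2-tetradecylquinoline
Conditions: 2 (2.5 equiv), AgNO3 (0.2 equiv), (NH4)2S2O8 (2.5 equiv, in portions), TFA (1.5 equiv), MeCN/H2O 1:1, 70 °C; aq Na2CO3 work-up, short basic alumina column
Reagents that add atoms: none
Why: Persulfate raises monovalent silver to divalent silver, which takes one electron from the carboxylate of 2, and loss of CO2 leaves the primary tetradecyl radical. This nucleophilic radical adds to C2 of N-protonated 1, the adduct radical cation loses the C2 proton, and the resulting α-amino radical is oxidised by persulfate or divalent silver to the rearomatised, protonated form of 3, so that only the C2–C1' bond is made. The reaction type is the silver-catalysed persulfate decarboxylative Minisci alkylation, long established for protonated quinolines and primary alkyl carboxylic acids. No ring is closed and no stereocentre arises. The selectivity required is C2 against C4 and against the benzo ring: the methoxy group occupies C4, the carbocyclic positions are too electron-rich for an alkyl radical, and after reaction no activated C–H is left, which should prevent a second alkylation. Working in aqueous MeCN above the melting point of 2 with portionwise persulfate should keep the fatty acid dissolved and the stationary radical concentration low.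

Step 2
Reactants: 3 4-methoxy-2-tetradecylquinoline
Product: 4 4-methoxy-1-methyl-2-tetradecylquinolinium trifluoromethanesulfonate
Conditions: MeOTf (1.2 equiv), CH2Cl2, 0 °C to rt; evaporate, triturate with cold pentane
Reagents that add atoms: methyl trifluoromethanesulfonate (MeOTf), COS(=O)(=O)C(F)(F)F
Why: In this Menshutkin quaternisation N1 is the only nucleophilic site and is made more electron-rich by the conjugated 4-methoxy donor, the strong electrophile MeOTf should overcome crowding by the C2 chain and the peri C8–H at room temperature, and the non-nucleophilic triflate stops the reaction at an ionic salt that can be washed free of hydrocarbon residues from step 1.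

Step 3
Reactants: 4 4-methoxy-1-methyl-2-tetradecylquinolinium trifluoromethanesulfonate
Product: 5 1-methyl-2-tetradecylquinolin-4(1H)-one (target)
Conditions: NaI (3 equiv), MeCN, reflux, N2 sweep; aq Na2S2O3 wash
Reagents that add atoms: none
Why: Iodide attacks the O-methyl carbon of the 4-methoxyquinolinium ion in an SN2 dealkylation (the closing half of a Hilbert–Johnson-type O-to-N alkyl transfer), the leaving group is the neutral, strongly stabilised vinylogous amide 5, and the volatile MeI is swept out so that reverse O-methylation cannot compete.

Compound list
1 | 4-methoxyquinoline | COc1ccnc2ccccc12 | starting material
2 | pentadecanoic acid | CCCCCCCCCCCCCCC(=O)O | starting material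
3 | 4-methoxy-2-tetradecylquinoline | CCCCCCCCCCCCCCc1cc(OC)c2ccccc2n1 | intermediate
4 | 4-methoxy-1-methyl-2-tetradecylquinolinium trifluoromethanesulfonate | CCCCCCCCCCCCCCc1cc(OC)c2ccccc2[n+]1C.[O-]S(=O)(=O)C(F)(F)F | intermediate
5 | 1-methyl-2-tetradecylquinolin-4(1H)-one | CCCCCCCCCCCCCCc1cc(=O)c2ccccc2n1C | target

Total step count: 3
Longest linear sequence: 3

Steps most likely to fail

**Step 1.**
- The methoxy donor lowers the electrophilicity of the quinolinium ion, so radical capture may be slow.
- The tetradecyl radical may then be lost to dimerisation, hydrogen abstraction or over-oxidation.
- Phase separation of the fatty acid, precipitation of silver pentadecanoate, or slow acid hydrolysis of the C4 ether could also erode conversion.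
- Fallback, from 1, polar instead of radical: oxidation with mCPBA in CH2Cl2 should give 4-methoxyquinoline 1-oxide F1.
- Tetradecylmagnesium chloride (C14H29MgCl) with catalytic CuCl and MgCl2 in Et2O/THF at rt then adds at C2, guided by coordination to the N-oxide oxygen. This gives the chloromagnesium salt of 4-methoxy-2-tetradecyl-1,2-dihydroquinolin-1-ol F2.
- That adduct eliminates in the same flask and rejoins the route at 3.

**Step 2.**
- Quaternisation may stall because N1 is flanked by the C2 chain and the C8–H, or the methylating agent may be consumed by adventitious water.
- Fallback, from 3, with the order of events reversed: cleavage of the methyl ether with 48% aq HBr in AcOH at reflux should give 2-tetradecylquinolin-4(1H)-one F3.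
- Deprotonation with NaH in DMF followed by MeI should alkylate the ambident anion mainly at nitrogen. This arrives directly at 5 and bypasses 4.
- Material alkylated at oxygen is 3 itself and can be recycled.

**Step 3.**
- The SN2 dealkylation may be incomplete, or may be reversed by re-methylation at oxygen if MeI is not removed.
- Fallback, from 4, breaking the C4–O bond instead of the O–CH3 bond: aq NaOH in THF at rt to 50 °C adds hydroxide to C4 of the quinolinium ring and expels methoxide by addition–elimination.
- This returns to the route at 5 without any new isolable compound.

Further compounds
F1 | step 1 | 4-methoxyquinoline 1-oxide | COc1cc[n+]([O-])c2ccccc12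
F2 | step 1 | 4-methoxy-2-tetradecyl-1,2-dihydroquinolin-1-ol, racemic, formed as its chloromagnesium salt and not isolated | CCCCCCCCCCCCCCC1C=C(OC)c2ccccc2N1O
F3 | step 2 | 2-tetradecylquinolin-4(1H)-one | CCCCCCCCCCCCCCc1cc(=O)c2ccccc2[nH]1
F0 | step 3 | none | none
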